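I am asked what holds most of the substrate when ash stops at 3.0 min and birch at 6.0 min, and how much it holds.

| flask | substrate | gas | remark | time |
|---|---|---|---|---|
| spring | 0.12 M | 18 mM (held) | run made earlier |  |
| autumn | 0.50 M | 18 mM (held) | run made earlier |  |
| ash | 0.25 M | 18 mM (held) |  | 3.0 min |
| birch | 0.25 M | 18 mM (held) |  | 6.0 min |

| run | time / s | isomer of the product / % | target / % | tautomer / % | substrate / % |
|---|---|---|---|---|---|
| spring | 10.0 | 10.6 | 0.3 | 0.3 | 88.8 |
| spring | 20.0 | 20.4 | 0.9 | 0.6 | 78.5 |
| spring | 50.0 | 40.8 | 1.8 | 0.1 | 57.5 |
| spring | 120 | 52.6 | 4.1 | 0 | 43.6 |
| autumn | 10.0 | 4.1 | 0 | 0.8 | 95.1 |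
| autumn | 20.0 | 7.6 | 0.5 | 0 | 91.6 |
| autumn | 50.0 | 17.6 | 0.7 | 0.5 | 79.8 |
| autumn | 120 | 35.8 | 1.8 | 0.3 | 60.9 |

(each reading ± 0.5 percentage points)

- which of these there is most of at the end, counted by the substrate in it, ash (tautomer / substrate / isomer of the product / target)
- which of these there is most of at the end, counted by the substrate in it, birch (tautomer / substrate / isomer of the product / target)
- final amount of the leader among these, as a percentage of the substrate charged, in ash
- final amount of the leader among these, as a percentage of the substrate charged, in birch

- at the start none of partner is dissolved
- the analysis behind the earlier runs scatters by 0.5 percentage points, standard deviation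
- steps under discussion: substrate <-> tautomer; substrate + partner <-> isomer of the product; partner + tautomer -> target; gas <-> partner

Gas dissolves to give partner, partner adds reversibly to substrate to give the isomer of the product, and partner with tautomer gives target. One thing looks wrong: the last autumn reading holds 179 mM of isomer, ten times the 18 mM at which the gas saturates. It clears up when I write the balance of partner: what has come in from the held gas equals dissolved partner plus isomer plus target, so partner is a flow, not a stock. Isomer plus target in autumn, divided by 120 s, I call the uptake rate, 1.57 mM s⁻¹.

The last spring readings give isomer over substrate of 1.21, which I take as near the plateau, so isomer can hold about 54.7% of the pool. In ash that is 137 mM, which the uptake rate delivers in 87.3 s, less than the 3.0 min of ash. So I expect isomer to lead, somewhat under that share once target is taken off.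

The forecast says isomer of the product for ash at 52% (47% to 57%) and isomer of the product for birch at 51% (45% to 56%), below my share; in its words, “Birch then drains slowly through target”.

The flask gives isomer of the product at 51.3% in ash and isomer of the product at 49.3% in birch, as forecast.

    substrate ⇌ tautomer (K = 0.00740, k = 0.0610 s⁻¹)
    substrate + partner ⇌ isomer of the product (K = 72.0 L mol⁻¹, k = 2.90 L mol⁻¹ s⁻¹)
    partner + tautomer → target (k = 7.00 L mol⁻¹ s⁻¹)
    gas ⇌ partner, rate k4*(csat - [partner]) (kL = 0.130 s⁻¹)

Ash is not at rest at 3.00 min. It has taken in 159 mM of partner, less than the 283 mM the uptake rate offers. At 30.0 min ash holds 28.1% isomer, 50.2% target and 21.6% substrate; at 60.0 min birch holds 13.8% isomer and 75.5% target. At those later times target holds most in both ash and birch .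

In a neighbour of ash charged with 0.62 M of substrate, the same share needs 216 s of uptake, longer than 3.0 min, so I get 283 mM taken in, 45.6% of its charge. The flask holds 40.2% isomer, 3.74% target and 0.0107 M partner, together 283 mM, and substrate leads at 55.6%.

The data were generated by integration for substances that don't exist; noise was put on by code.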